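Ring A is disconnected across two bonds, methyl-bearing carbon to phenol carbon and siloxy-bearing carbon to the C–H carbon, which divides it into a 3-ethoxy-4-alkylcyclobutenone and 1-(triisopropylsiloxy)propyne. The feature exploited is that in ring A both the methyl carbon and the carbon bonded to C7 lie between two oxygenated carbons, while the sixth carbon can stay unsubstituted for late acylation. One thermal pericyclic cascade forms both bonds, closes ring A and fixes every substituent position, leaving the C7 stereocentre (set earlier by iminium catalysis) untouched. The precursor is a cyclobutenone whose C4 carries C7 with its isobutyl group and ring B, masked as a methyl enol ether.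

Key step: step 8

Assumption: syncarpic acid, ethoxyacetylene (hexane solution) and 1-propynyllithium are taken as purchasable; ring A is the phloroglucinol ring, ring B the tetramethylcyclohexenedione ring and C7 the methine joining them.

Step 1
Reactants: 1 isovaleraldehyde (3-methylbutanal); 2 (triphenylphosphoranylidene)acetaldehyde
Product: 3 (E)-5-methylhex-2-enal
Conditions: 1 (1.5 equiv), PhMe, 80 °C; distillation
Reagents that add atoms: none
Why: Wittig olefination with a formyl-stabilised ylide is E-selective, and the excess of the volatile aldehyde suppresses a second homologation of the product enal.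

Step 2
Reactants: 3 (E)-5-methylhex-2-enal; 4 syncarpic acid (2,2,4,4-tetramethylcyclohexane-1,3,5-trione)
Product: 5 (4S)-2-hydroxy-4-(2-methylpropyl)-6,6,8,8-tetramethyl-3,4-dihydro-2H-chromene-5,7(6H,8H)-dione (lactol; both C2 anomers)
Conditions: (R)-2-[diphenyl(trimethylsilyloxy)methyl]pyrrolidine (10 mol%), CH2Cl2, 0 °C → rt
Reagents that add atoms: none
Why: Iminium-catalysed Michael addition of a cyclic 1,3-diketone enol to an enal, an established reaction class, is followed by hemiacetal closure that withdraws the adduct from retro-addition; the diphenyl(siloxy)methyl group of the R catalyst shields one face of the s-trans E-iminium ion, so C2 of syncarpic acid adds to the other face of the beta-carbon and sets C7 (chromene C4) as S.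

Step 3
Reactants: 5 lactol
Product: 6 (4S)-4-(2-methylpropyl)-6,6,8,8-tetramethyl-3,4-dihydro-2H-chromene-2,5,7(6H,8H)-trione (enol lactone)
Conditions: PhI(OAc)2 (1.3 equiv), TEMPO (10 mol%), CH2Cl2, rt
Reagents that add atoms: none
Why: Oxoammonium-mediated oxidation of a lactol to the lactone (TEMPO with PhI(OAc)2 as terminal oxidant) converts both anomers into one compound and touches neither the vinylogous ester nor the stereocentre.

Step 4
Reactants: 6 enol lactone
Product: 8 benzyl (3S)-3-(2-methoxy-3,3,5,5-tetramethyl-4,6-dioxocyclohex-1-en-1-yl)-5-methylhexanoate, via enol benzyl ester 7 (not isolated)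
Conditions: BnOH (1.5 equiv), DBU (1.1 equiv), THF, 0 °C → rt; AcOH (1.2 equiv); then TMSCHN2 (4 equiv), PhMe/MeOH 4:1, 0 °C → rt
Reagents that add atoms: benzyl alcohol, OCc1ccccc1; trimethylsilyldiazomethane, C[Si](C)(C)C=[N+]=[N-]
Why: Alcoholysis of an activated enol ester (the triketone enolate is an excellent leaving group) is followed by O-methylation of the acidic enol with a diazoalkane; the two carbonyls flanking C2 of ring B are constitutionally equivalent, so only one enol ether can form, and no base able to affect C7 is present.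

Step 5
Reactants: 8 benzyl ester
Product: 9 (3S)-3-(2-methoxy-3,3,5,5-tetramethyl-4,6-dioxocyclohex-1-en-1-yl)-5-methylhexanoic acid
Conditions: H2 (1 atm), 10% Pd/C, EtOAc, rt; filtration, evaporation, used at once
Reagents that add atoms: none
Why: Hydrogenolysis of a benzyl ester frees the acid under neutral, non-aqueous conditions, so the vinylogous methyl ester never meets hydroxide or aqueous acid; the tetrasubstituted enol ether alkene and the hindered ketones are not reduced.

Step 6
Reactants: 9 acid; 10 ethoxyacetylene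
Product: 13 3-ethoxy-4-[(1S)-1-(2-methoxy-3,3,5,5-tetramethyl-4,6-dioxocyclohex-1-en-1-yl)-3-methylbutyl]cyclobut-2-en-1-one (both C4 epimers), via acid chloride 11 (not isolated), via alkylketene 12 (not isolated)
Conditions: 1-chloro-N,N,2-trimethylprop-1-en-1-amine (1.1 equiv), CH2Cl2, 0 °C; then slow addition to 10 (5 equiv), Et3N (1.5 equiv), CH2Cl2, 0 °C → rt
Reagents that add atoms: none
Why: Ketene–alkyne [2+2] cycloaddition: the acid chloride, made without HCl, is dehydrochlorinated by Et3N to the aldoketene, whose carbonyl carbon bonds to the nucleophilic CH terminus of the ynol ether, which places OEt at C3 and the C7 unit at C4; the new C4 centre forms as both epimers, which does not matter because C4 becomes sp2 in step 8, and C7 has no acidic hydrogen.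

Step 7
Reactants: 14 1-propynyllithium (CH3C≡CLi)
Product: 16 1-(triisopropylsiloxy)propyne, via lithium propynolate 15 (not isolated)
Conditions: t-BuOOH (anhydrous, in decane), LiN(SiMe3)2, THF, −78 °C; 14, −78 → 0 °C; then i-Pr3SiOTf, −78 → 0 °C
Reagents that add atoms: tert-butyl hydroperoxide, CC(C)(C)OO; triisopropylsilyl trifluoromethanesulfonate, CC(C)[Si](C(C)C)(C(C)C)OS(=O)(=O)C(F)(F)F
Why: Oxidation of a lithium acetylide to the ynolate by lithium tert-butyl peroxide (the acetylide carbon attacks the oxenoid oxygen and expels tert-butoxide) and O-silylation of the ynolate by the bulky silyl triflate is the standard ynolate route to 1-siloxyalkynes.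

Step 8
Reactants: 13 cyclobutenone; 16 1-(triisopropylsiloxy)propyne
Product: 21 2-[(1S)-1-[6-ethoxy-2-hydroxy-3-methyl-4-(triisopropylsiloxy)phenyl]-3-methylbutyl]-3-methoxy-4,4,6,6-tetramethylcyclohex-2-ene-1,5-dione, via vinylketene 17 (not isolated), via 4-vinylcyclobutenone 18 (not isolated), via dienylketene 19 (not isolated), via cyclohexadienone 20 (not isolated)
Conditions: 16 (2 equiv), PhMe, 110 °C, sealed tube, Ar
Reagents that add atoms: none
Why: Danheiser benzannulation: thermal 4-pi electrocyclic opening of 13 (C4 substituent rotating outward) gives vinylketene 17, the nucleophilic methyl-bearing carbon of 16 attacks its ketene carbon in a regiospecific [2+2] cycloaddition to 18, and a second 4-pi opening gives dienylketene 19. Ring A is closed by thermal disrotatory 6-pi electrocyclisation of 19, which joins the ketene carbon to the former C4, and dienone 20 tautomerises to the phenol. The closest known reaction type is the benzannulation of cyclobutenones with 1-siloxyalkynes to resorcinol monosilyl ethers; a 3-alkoxy-4-alkylcyclobutenone is a less common member of the same substrate class. No stereocentre is formed: both C4 epimers of 13 give the same vinylketene, and C7 carries no acidic or migrating group under neutral thermal conditions, so its S configuration from step 2 is kept. The selectivity needed is regiochemical (methyl next to the new OH, siloxy next to the ring C–H) and is secured by the polarisation of the siloxyalkyne together with the fixed connectivity of 13; outward rotation keeps the C7–H bond away from the ketene, and ring B has no OH that could trap a ketene.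

Step 9
Reactants: 21 silyl ether
Product: 22 2-[(1S)-1-(6-ethoxy-2,4-dihydroxy-3-methylphenyl)-3-methylbutyl]-3-methoxy-4,4,6,6-tetramethylcyclohex-2-ene-1,5-dione
Conditions: n-Bu4NF (1.1 equiv), AcOH (1.2 equiv), THF, 0 °C
Reagents that add atoms: none
Why: Fluoride-induced cleavage of the aryl silyl ether (Si–F bond formation), buffered with AcOH so that the electron-rich phenolate is not left exposed to base or air, leaves the alkyl ethers and the enol ether untouched.

Step 10
Reactants: 22 resorcinol; 23 3-phenylpropanoyl chloride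
Product: 24 2-[(1S)-1-[6-ethoxy-2,4-dihydroxy-3-methyl-5-(3-phenylpropanoyl)phenyl]-3-methylbutyl]-3-methoxy-4,4,6,6-tetramethylcyclohex-2-ene-1,5-dione
Conditions: 23 (1.2 equiv), TiCl4 (2.5 equiv), CH2Cl2, −40 → 0 °C
Reagents that add atoms: none
Why: Friedel–Crafts acylation directed ortho to a titanium phenoxide: the only unsubstituted carbon of ring A lies ortho to the freed OH and para to the other OH, so the site is unambiguous, and the low temperature is chosen to spare the ring B enol ether and the C7–aryl bond.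

Step 11
Reactants: 24 aryl ketone
Product: 25 3-hydroxy-2-[(1S)-3-methyl-1-[2,4,6-trihydroxy-3-methyl-5-(3-phenylpropanoyl)phenyl]butyl]-4,4,6,6-tetramethylcyclohex-2-ene-1,5-dione (target)
Conditions: BCl3 (6 equiv), n-Bu4NI (5 equiv), CH2Cl2, −78 → 0 °C; MeOH, then pH 5 buffer
Reagents that add atoms: none
Why: Lewis acid-assisted SN2 dealkylation: BCl3 binds the twisted, di-ortho-substituted ethoxy oxygen and the ring B vinylogous ester carbonyl, iodide removes ethyl and methyl as alkyl iodides at or below 0 °C, and hydrolysis of the boron esters frees the phenol and the enol without involving C7.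

Compound list

1 | isovaleraldehyde (3-methylbutanal) | CC(C)CC=O | starting material
2 | (triphenylphosphoranylidene)acetaldehyde | O=CC=P(c1ccccc1)(c1ccccc1)c1ccccc1 | starting material
3 | (E)-5-methylhex-2-enal | CC(C)C/C=C/C=O | intermediate
4 | syncarpic acid (2,2,4,4-tetramethylcyclohexane-1,3,5-trione) | CC1(C)C(=O)CC(=O)C(C)(C)C1=O | starting material
5 | (4S)-2-hydroxy-4-(2-methylpropyl)-6,6,8,8-tetramethyl-3,4-dihydro-2H-chromene-5,7(6H,8H)-dione (both C2 anomers) | OC1C[C@H](CC(C)C)C2=C(O1)C(C)(C)C(=O)C(C)(C)C2=O | intermediate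
6 | (4S)-4-(2-methylpropyl)-6,6,8,8-tetramethyl-3,4-dihydro-2H-chromene-2,5,7(6H,8H)-trione | O=C1C[C@H](CC(C)C)C2=C(O1)C(C)(C)C(=O)C(C)(C)C2=O | intermediate
7 | benzyl (3S)-3-(2-hydroxy-3,3,5,5-tetramethyl-4,6-dioxocyclohex-1-en-1-yl)-5-methylhexanoate (not isolated) | O=C(OCc1ccccc1)C[C@H](CC(C)C)C1=C(O)C(C)(C)C(=O)C(C)(C)C1=O | intermediate
8 | benzyl (3S)-3-(2-methoxy-3,3,5,5-tetramethyl-4,6-dioxocyclohex-1-en-1-yl)-5-methylhexanoate | O=C(OCc1ccccc1)C[C@H](CC(C)C)C1=C(OC)C(C)(C)C(=O)C(C)(C)C1=O | intermediate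
9 | (3S)-3-(2-methoxy-3,3,5,5-tetramethyl-4,6-dioxocyclohex-1-en-1-yl)-5-methylhexanoic acid | OC(=O)C[C@H](CC(C)C)C1=C(OC)C(C)(C)C(=O)C(C)(C)C1=O | intermediate
10 | ethoxyacetylene (ethoxyethyne) | CCOC#C | starting material
11 | (3S)-3-(2-methoxy-3,3,5,5-tetramethyl-4,6-dioxocyclohex-1-en-1-yl)-5-methylhexanoyl chloride (not isolated) | ClC(=O)C[C@H](CC(C)C)C1=C(OC)C(C)(C)C(=O)C(C)(C)C1=O | intermediate
12 | (3S)-3-(2-methoxy-3,3,5,5-tetramethyl-4,6-dioxocyclohex-1-en-1-yl)-5-methylhex-1-en-1-one (alkylketene; not isolated) | O=C=C[C@H](CC(C)C)C1=C(OC)C(C)(C)C(=O)C(C)(C)C1=O | intermediate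
13 | 3-ethoxy-4-[(1S)-1-(2-methoxy-3,3,5,5-tetramethyl-4,6-dioxocyclohex-1-en-1-yl)-3-methylbutyl]cyclobut-2-en-1-one (both C4 epimers) | O=C1C=C(OCC)C1[C@H](CC(C)C)C2=C(OC)C(C)(C)C(=O)C(C)(C)C2=O | intermediate
14 | 1-propynyllithium | CC#C[Li] | starting material
15 | lithium prop-1-yn-1-olate (not isolated) | CC#CO[Li] | intermediate
16 | 1-(triisopropylsiloxy)propyne | CC#CO[Si](C(C)C)(C(C)C)C(C)C | intermediate
17 | (5S)-3-ethoxy-5-(2-methoxy-3,3,5,5-tetramethyl-4,6-dioxocyclohex-1-en-1-yl)-7-methylocta-1,3-dien-1-one (vinylketene; C7 unit trans to the ketene carbon; not isolated) | O=C=C/C(OCC)=C/[C@H](CC(C)C)C1=C(OC)C(C)(C)C(=O)C(C)(C)C1=O | intermediate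
18 | 4-[(3S)-1-ethoxy-3-(2-methoxy-3,3,5,5-tetramethyl-4,6-dioxocyclohex-1-en-1-yl)-5-methylhex-1-en-1-yl]-2-methyl-3-(triisopropylsiloxy)cyclobut-2-en-1-one (not isolated) | CC1=C(O[Si](C(C)C)(C(C)C)C(C)C)C(C1=O)/C(OCC)=C/[C@H](CC(C)C)C2=C(OC)C(C)(C)C(=O)C(C)(C)C2=O | intermediate
19 | (7S)-5-ethoxy-7-(2-methoxy-3,3,5,5-tetramethyl-4,6-dioxocyclohex-1-en-1-yl)-2,9-dimethyl-3-(triisopropylsiloxy)deca-1,3,5-trien-1-one (dienylketene; not isolated) | O=C=C(C)/C(O[Si](C(C)C)(C(C)C)C(C)C)=C\C(OCC)=C\[C@H](CC(C)C)C1=C(OC)C(C)(C)C(=O)C(C)(C)C1=O | intermediate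
20 | 5-ethoxy-6-[(1S)-1-(2-methoxy-3,3,5,5-tetramethyl-4,6-dioxocyclohex-1-en-1-yl)-3-methylbutyl]-2-methyl-3-(triisopropylsiloxy)cyclohexa-2,4-dien-1-one (not isolated) | O=C1C(C)=C(O[Si](C(C)C)(C(C)C)C(C)C)C=C(OCC)C1[C@H](CC(C)C)C2=C(OC)C(C)(C)C(=O)C(C)(C)C2=O | intermediate
21 | 2-[(1S)-1-[6-ethoxy-2-hydroxy-3-methyl-4-(triisopropylsiloxy)phenyl]-3-methylbutyl]-3-methoxy-4,4,6,6-tetramethylcyclohex-2-ene-1,5-dione | Cc1c(O[Si](C(C)C)(C(C)C)C(C)C)cc(OCC)c([C@H](CC(C)C)C2=C(OC)C(C)(C)C(=O)C(C)(C)C2=O)c1O | intermediate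
22 | 2-[(1S)-1-(6-ethoxy-2,4-dihydroxy-3-methylphenyl)-3-methylbutyl]-3-methoxy-4,4,6,6-tetramethylcyclohex-2-ene-1,5-dione | Cc1c(O)cc(OCC)c([C@H](CC(C)C)C2=C(OC)C(C)(C)C(=O)C(C)(C)C2=O)c1O | intermediate
23 | 3-phenylpropanoyl chloride | O=C(Cl)CCc1ccccc1 | starting material
24 | 2-[(1S)-1-[6-ethoxy-2,4-dihydroxy-3-methyl-5-(3-phenylpropanoyl)phenyl]-3-methylbutyl]-3-methoxy-4,4,6,6-tetramethylcyclohex-2-ene-1,5-dione | Cc1c(O)c(C(=O)CCc2ccccc2)c(OCC)c([C@H](CC(C)C)C2=C(OC)C(C)(C)C(=O)C(C)(C)C2=O)c1O | intermediate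
25 | 3-hydroxy-2-[(1S)-3-methyl-1-[2,4,6-trihydroxy-3-methyl-5-(3-phenylpropanoyl)phenyl]butyl]-4,4,6,6-tetramethylcyclohex-2-ene-1,5-dione | Cc1c(O)c(C(=O)CCc2ccccc2)c(O)c([C@H](CC(C)C)C2=C(O)C(C)(C)C(=O)C(C)(C)C2=O)c1O | target

Total step count: 11. Longest linear sequence: 10 steps (steps 1 to 6 and 8 to 11, from isovaleraldehyde); step 7 is a one-step branch.

Steps most likely to fail

Step 8. The vinylogous-ester stabilisation of 13 may slow the first ring opening. Self-condensation of the vinylketene, acylation of the product phenol by ketene, or addition–elimination of the new phenol onto the ring B enol ether could then outrun the bimolecular cycloaddition. The fallback gives up the pericyclic ring construction and attaches a preformed ring A to C7 by conjugate addition. Knoevenagel condensation of 4 with 1 (secondary amine, then acid) gives 2-(3-methylbutylidene)-4,4,6,6-tetramethylcyclohexane-1,3,5-trione F1. Commercial 2-methylphloroglucinol is acylated with 23 (AlCl3, CH2Cl2/PhNO2) to 1-(2,4,6-trihydroxy-3-methylphenyl)-3-phenylpropan-1-one F2. The single free ring carbon of F2 adds to F1 in a Friedel–Crafts-type Michael addition to give racemic 3-hydroxy-2-[3-methyl-1-[2,4,6-trihydroxy-3-methyl-5-(3-phenylpropanoyl)phenyl]butyl]-4,4,6,6-tetramethylcyclohex-2-ene-1,5-dione F3. The S enantiomer is then separated by preparative chromatography on a chiral stationary phase. This fallback sets out from 4, 1 and 23 and comes back to the route at 25.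

Step 6. Self-condensation of the aldoketene may outrun the slow bimolecular cycloaddition. Intramolecular O-acylation of the ring B vinylogous ester by the acyl chloride or the ketene, with loss of chloromethane, may also divert material; this would only regenerate lactone 6, which can be recycled through steps 4 and 5. The fallback uses a more nucleophilic two-carbon partner and finishes by elimination. Ketene 12, generated as in step 6 but in the presence of 1,1-diethoxyethene, should undergo [2+2] cycloaddition to 3,3-diethoxy-2-[(1S)-1-(2-methoxy-3,3,5,5-tetramethyl-4,6-dioxocyclohex-1-en-1-yl)-3-methylbutyl]cyclobutan-1-one F4. DBU in CH2Cl2 at 0 °C then removes ethanol by E1cB elimination through the unsubstituted, less hindered methylene, which gives the vinylogous ester with the alkyl group on the sp3 carbon. This fallback sets out from 9 and comes back at 13.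

Step 11. De-ethylation of the hindered aryl ether may stay incomplete. Once the ring B enol is free, the Lewis acid may promote cyclodehydration between a phenolic OH and ring B, or reversible cleavage of the C7–aryl bond with erosion of enantiopurity. The fallback changes the spectator group on ring A so that no boron halide is needed:
- From 9, step 6 is run with tert-butoxyethyne (a known reagent) to give 3-tert-butoxy-4-[(1S)-1-(2-methoxy-3,3,5,5-tetramethyl-4,6-dioxocyclohex-1-en-1-yl)-3-methylbutyl]cyclobut-2-en-1-one F5.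
- The conditions of step 8 give 2-[(1S)-1-[6-tert-butoxy-2-hydroxy-3-methyl-4-(triisopropylsiloxy)phenyl]-3-methylbutyl]-3-methoxy-4,4,6,6-tetramethylcyclohex-2-ene-1,5-dione F6.
- The conditions of step 9 give 2-[(1S)-1-(6-tert-butoxy-2,4-dihydroxy-3-methylphenyl)-3-methylbutyl]-3-methoxy-4,4,6,6-tetramethylcyclohex-2-ene-1,5-dione F7.
- TiCl4 acylation with 23 as in step 10 should remove the tert-butyl ether as 2-methylpropene in the same operation and give 3-methoxy-2-[(1S)-3-methyl-1-[2,4,6-trihydroxy-3-methyl-5-(3-phenylpropanoyl)phenyl]butyl]-4,4,6,6-tetramethylcyclohex-2-ene-1,5-dione F8.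
- LiCl in DMF at 90 °C then demethylates the vinylogous ester by SN2 attack at methyl under neutral conditions, giving 25.

This fallback sets out from 9 and comes back at 25.

Further compounds

F1 | step 8 | 2-(3-methylbutylidene)-4,4,6,6-tetramethylcyclohexane-1,3,5-trione | CC(C)CC=C1C(=O)C(C)(C)C(=O)C(C)(C)C1=O
F2 | step 8 | 1-(2,4,6-trihydroxy-3-methylphenyl)-3-phenylpropan-1-one | Cc1c(O)cc(O)c(C(=O)CCc2ccccc2)c1O
F3 | step 8 | racemic 3-hydroxy-2-[3-methyl-1-[2,4,6-trihydroxy-3-methyl-5-(3-phenylpropanoyl)phenyl]butyl]-4,4,6,6-tetramethylcyclohex-2-ene-1,5-dione | Cc1c(O)c(C(=O)CCc2ccccc2)c(O)c(C(CC(C)C)C2=C(O)C(C)(C)C(=O)C(C)(C)C2=O)c1O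
F4 | step 6 | 3,3-diethoxy-2-[(1S)-1-(2-methoxy-3,3,5,5-tetramethyl-4,6-dioxocyclohex-1-en-1-yl)-3-methylbutyl]cyclobutan-1-one | O=C1CC(OCC)(OCC)C1[C@H](CC(C)C)C2=C(OC)C(C)(C)C(=O)C(C)(C)C2=O
F5 | step 11 | 3-tert-butoxy-4-[(1S)-1-(2-methoxy-3,3,5,5-tetramethyl-4,6-dioxocyclohex-1-en-1-yl)-3-methylbutyl]cyclobut-2-en-1-one | O=C1C=C(OC(C)(C)C)C1[C@H](CC(C)C)C2=C(OC)C(C)(C)C(=O)C(C)(C)C2=O
F6 | step 11 | 2-[(1S)-1-[6-tert-butoxy-2-hydroxy-3-methyl-4-(triisopropylsiloxy)phenyl]-3-methylbutyl]-3-methoxy-4,4,6,6-tetramethylcyclohex-2-ene-1,5-dione | Cc1c(O[Si](C(C)C)(C(C)C)C(C)C)cc(OC(C)(C)C)c([C@H](CC(C)C)C2=C(OC)C(C)(C)C(=O)C(C)(C)C2=O)c1O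
F7 | step 11 | 2-[(1S)-1-(6-tert-butoxy-2,4-dihydroxy-3-methylphenyl)-3-methylbutyl]-3-methoxy-4,4,6,6-tetramethylcyclohex-2-ene-1,5-dione | Cc1c(O)cc(OC(C)(C)C)c([C@H](CC(C)C)C2=C(OC)C(C)(C)C(=O)C(C)(C)C2=O)c1O
F8 | step 11 | 3-methoxy-2-[(1S)-3-methyl-1-[2,4,6-trihydroxy-3-methyl-5-(3-phenylpropanoyl)phenyl]butyl]-4,4,6,6-tetramethylcyclohex-2-ene-1,5-dione | Cc1c(O)c(C(=O)CCc2ccccc2)c(O)c([C@H](CC(C)C)C2=C(OC)C(C)(C)C(=O)C(C)(C)C2=O)c1O
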